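**Retrosynthetic overview**
1. Target ⇒ cut the aryl–CH2 bond of the methylene bridge: a latent pyrone quinone methide (an arylthiomethyl pyrone, unmasked by visible-light photoredox C–S cleavage) plus a pentasubstituted acylphloroglucinol methyl ether with one free ring CH.
2. Acyl arene ⇒ cut aryl–C(=O): photo-Fries rearrangement of the mono-(R)-2-methylbutanoate of symmetric 2-prenyl-5-methoxyresorcinol, where ortho and para migration give the same ketone; the acid is the only source of chirality.
3. 2-Prenyl-5-methoxyresorcinol ⇒ 5-methoxyresorcinol + prenol (surface-templated ortho-allylation).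
4. Thioether ⇒ pyrone + formaldehyde + 4-methoxybenzenethiol; pyrone ⇒ silyl enol ether of pentan-3-one + malonyl dichloride.
5. Ring order: the pyran-2-one ring is the only ring built (step 1); the benzene ring is bought.

Assumption: the target SMILES encodes an (R)-2-methylbutanoyl group, so enantiopure (R)-2-methylbutanoic acid is the purchased chiral material; 3-(trimethylsilyloxy)pent-2-ene is taken as a catalogue reagent.

**Step 1**
Reactants: 1 3-(trimethylsilyloxy)pent-2-ene (E/Z mixture); 2 malonyl dichloride
Product: 3 6-ethyl-4-hydroxy-5-methyl-2H-pyran-2-one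
Conditions: Et2O, −78 °C → rt
Reagents that add atoms: none
Why: Effenberger-type pyrone synthesis, in which the silyl enol ether is C-acylated by one acid chloride and the enol oxygen of the resulting diketo acid chloride closes the lactone with the second; no stereocenter.

**Step 2**
Reactants: 3 6-ethyl-4-hydroxy-5-methyl-2H-pyran-2-one; 4 formaldehyde (as paraformaldehyde)
Product: 5 6-ethyl-4-hydroxy-3-{[(4-methoxyphenyl)sulfanyl]methyl}-5-methyl-2H-pyran-2-one
Conditions: (CH2O)n, 4-MeOC6H4SH (1.5 equiv, premixed with the paraformaldehyde), piperidine/AcOH (10 mol%), EtOH, 60 °C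
Reagents that add atoms: 4-methoxybenzenethiol, COc1ccc(S)cc1
Why: Three-component thia-Mannich reaction (Knoevenagel condensation then thia-Michael addition), in which the soft thiol in excess captures the methylidene intermediate faster than a second pyrone and gives a bench-stable latent quinone methide; no stereocenter.

**Step 3**
Reactants: 6 5-methoxybenzene-1,3-diol (5-methoxyresorcinol); 7 3-methylbut-2-en-1-ol (prenol)
Product: 8 5-methoxy-2-(3-methylbut-2-en-1-yl)benzene-1,3-diol
Conditions: acidic Al2O3, ClCH2CH2Cl, 80 °C
Reagents that add atoms: none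
Why: Alumina-templated Friedel–Crafts ortho-allylation, in which both phenolic OH groups bind the acidic surface and the prenyl unit is delivered to the carbon ortho to both oxygens, keeping the product symmetric so that no later regiochemical choice arises; no stereocenter.

**Step 4**
Reactants: 8 5-methoxy-2-(3-methylbut-2-en-1-yl)benzene-1,3-diol (3 equiv, excess recovered); 9 (2R)-2-methylbutanoic acid
Product: 10 3-hydroxy-5-methoxy-2-(3-methylbut-2-en-1-yl)phenyl (2R)-2-methylbutanoate
Conditions: DCC (1.1 equiv), 4-(dimethylamino)pyridine (5 mol%), CH2Cl2, 0 °C → rt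
Reagents that add atoms: none
Why: Steglich esterification of a symmetric diol used in excess gives the monoester whichever OH reacts, and the carbodiimide activation avoids the ketene pathway, so the purchased (R) centre is carried over unchanged.

**Step 5**
Reactants: 10 3-hydroxy-5-methoxy-2-(3-methylbut-2-en-1-yl)phenyl (2R)-2-methylbutanoate
Product: 11 (2R)-1-[2,4-dihydroxy-6-methoxy-3-(3-methylbut-2-en-1-yl)phenyl]-2-methylbutan-1-one
Conditions: hν (254 nm), degassed cyclohexane (5 mM), quartz flow coil, 20 °C
Reagents that add atoms: none
Why: Photo-Fries rearrangement, in which ArO–C(O) homolysis and in-cage recombination put the acyl group on the free ortho or the para carbon, which give the same ketone because the other ortho site carries the prenyl group; the sigma-acyl radical recombines far faster than it decarbonylates and no acid or base touches the alpha-hydrogen, so the (R) centre is retained.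

**Step 6**
Reactants: 5 6-ethyl-4-hydroxy-3-{[(4-methoxyphenyl)sulfanyl]methyl}-5-methyl-2H-pyran-2-one (1.3 equiv); 11 (2R)-1-[2,4-dihydroxy-6-methoxy-3-(3-methylbut-2-en-1-yl)phenyl]-2-methylbutan-1-one
Product: 13 3-{[2,4-dihydroxy-6-methoxy-5-[(2R)-2-methylbutanoyl]-3-(3-methylbut-2-en-1-yl)phenyl]methyl}-6-ethyl-4-hydroxy-5-methyl-2H-pyran-2-one, via quinone methide 6-ethyl-5-methyl-3-methylidenepyran-2,4-dione 12 (not isolated)
Conditions: 2,4,5,6-tetra(carbazol-9-yl)isophthalonitrile (4CzIPN, 2 mol%), blue LEDs (450 nm), degassed MeCN, Ar, 20 °C
Reagents that add atoms: none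
Why: Proposed new method: the excited organophotocatalyst (about +1.35 V vs SCE) should oxidise only the electron-rich aryl sulfide of 5 (about +1.2 V, below phenol 11 and the prenyl alkene), the sulfide radical cation loses the enol proton and the arylthiyl radical by mesolytic C–S cleavage to give quinone methide 12 at 20 °C, the reduced catalyst hands the electron back to the thiyl radical (redox-neutral, thiol released), and 12 is trapped irreversibly by Friedel–Crafts/Michael addition of the only free ring carbon of 11 while thiol re-addition merely regenerates 5; the closest known reaction type is visible-light photoredox C–S cleavage of benzylic thioethers to carbocations or ortho-quinone methides that are trapped by electron-rich arenes; no stereocenter is formed and the (R) centre is untouched under these neutral conditions.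

**Compound list**
1 | 3-(trimethylsilyloxy)pent-2-ene (E/Z mixture) | CC=C(CC)O[Si](C)(C)C | starting material
2 | malonyl dichloride | O=C(Cl)CC(=O)Cl | starting material
3 | 6-ethyl-4-hydroxy-5-methyl-2H-pyran-2-one | CCc1oc(=O)cc(O)c1C | intermediate
4 | formaldehyde (paraformaldehyde) | C=O | starting material
5 | 6-ethyl-4-hydroxy-3-{[(4-methoxyphenyl)sulfanyl]methyl}-5-methyl-2H-pyran-2-one | CCc1oc(=O)c(CSc2ccc(OC)cc2)c(O)c1C | intermediate
6 | 5-methoxybenzene-1,3-diol | COc1cc(O)cc(O)c1 | starting material
7 | 3-methylbut-2-en-1-ol | CC(C)=CCO | starting material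
8 | 5-methoxy-2-(3-methylbut-2-en-1-yl)benzene-1,3-diol | COc1cc(O)c(CC=C(C)C)c(O)c1 | intermediate
9 | (2R)-2-methylbutanoic acid | CC[C@@H](C)C(=O)O | starting material
10 | 3-hydroxy-5-methoxy-2-(3-methylbut-2-en-1-yl)phenyl (2R)-2-methylbutanoate | CC[C@@H](C)C(=O)Oc1cc(OC)cc(O)c1CC=C(C)C | intermediate
11 | (2R)-1-[2,4-dihydroxy-6-methoxy-3-(3-methylbut-2-en-1-yl)phenyl]-2-methylbutan-1-one | CC[C@@H](C)C(=O)c1c(O)c(CC=C(C)C)c(O)cc1OC | intermediate
12 | 6-ethyl-5-methyl-3-methylidene-2H-pyran-2,4(3H)-dione | CCC1=C(C)C(=O)C(=C)C(=O)O1 | intermediate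
13 | 3-{[2,4-dihydroxy-6-methoxy-5-[(2R)-2-methylbutanoyl]-3-(3-methylbut-2-en-1-yl)phenyl]methyl}-6-ethyl-4-hydroxy-5-methyl-2H-pyran-2-one | CCc1oc(=O)c(Cc2c(O)c(CC=C(C)C)c(O)c(C(=O)[C@H](C)CC)c2OC)c(O)c1C | target

**Step count and risks**
Total steps: 6. Longest linear sequence: 4 steps (3 → 4 → 5 → 6, from 5-methoxyresorcinol); the pyrone branch is 2 steps before the union.

Most likely to fail:

Step 6 (the proposed new photoredox union). Possible failures are unselective oxidation of phenol 11, slow C–S fragmentation, and thiyl-radical chemistry at the prenyl group (hydrothiolation or alkene migration). The fallback uses the established thermal amine-elimination route; it sets out from 3 and 11 and comes back at 13. Pyrone 3 is treated with dimethylmethylideneammonium iodide in CH2Cl2/MeCN to form 3-[(dimethylamino)methyl]-6-ethyl-4-hydroxy-5-methyl-2H-pyran-2-one F6 in situ. Then 11 is added and the mixture is warmed to 40 °C. Thermal loss of dimethylamine gives the same quinone methide 12, which the free ring carbon of 11 traps to give 13.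

Step 3 (regioselective prenylation). The isomer prenylated between OH and OMe, double prenylation and chroman formation may compete. The fallback replaces surface templating by directed ortho-metalation; it sets out from 6 and comes back at 8. Diol 6 is protected as 1-methoxy-3,5-bis(methoxymethoxy)benzene F1 (chloromethyl methyl ether, i-Pr2NEt, CH2Cl2). F1 is lithiated between the two acetal oxygens with n-BuLi in THF at 0 °C to give [4-methoxy-2,6-bis(methoxymethoxy)phenyl]lithium F2. F2 is alkylated with prenyl bromide (CuBr·SMe2, 10 mol%) to give 5-methoxy-1,3-bis(methoxymethoxy)-2-(3-methylbut-2-en-1-yl)benzene F3. The acetals are then cleaved (HCl, MeOH, rt) to return to 8.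

Step 5 (photo-Fries with the prenyl group present). Phenol–alkene photocyclisation to a chroman, cage escape back to 8, and inner-filter stalling by product 11 are the concerns. The fallback moves the rearrangement ahead of the alkene; it sets out from 6 and 9 and comes back at 11. Excess 6 is esterified with 9 (DCC, 4-(dimethylamino)pyridine, CH2Cl2) to give 3-hydroxy-5-methoxyphenyl (2R)-2-methylbutanoate F4. Irradiation at 254 nm in cyclohexane gives (2R)-1-(2,4-dihydroxy-6-methoxyphenyl)-2-methylbutan-1-one F5; migration to the carbon next to the methoxy group and para migration converge on this ketone, and the regioisomer is removed by chromatography. C-prenylation between the two hydroxyls (prenyl bromide, aqueous KOH, 0 °C, regioisomer separated) then returns to 11.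

**Further compounds**
F1 | step 3 | 1-methoxy-3,5-bis(methoxymethoxy)benzene | COCOc1cc(OC)cc(OCOC)c1
F2 | step 3 | [4-methoxy-2,6-bis(methoxymethoxy)phenyl]lithium | [Li]c1c(OCOC)cc(OC)cc1OCOC
F3 | step 3 | 5-methoxy-1,3-bis(methoxymethoxy)-2-(3-methylbut-2-en-1-yl)benzene | COCOc1cc(OC)cc(OCOC)c1CC=C(C)C
F4 | step 5 | 3-hydroxy-5-methoxyphenyl (2R)-2-methylbutanoate | CC[C@@H](C)C(=O)Oc1cc(O)cc(OC)c1
F5 | step 5 | (2R)-1-(2,4-dihydroxy-6-methoxyphenyl)-2-methylbutan-1-one | CC[C@@H](C)C(=O)c1c(O)cc(O)cc1OC
F6 | step 6 | 3-[(dimethylamino)methyl]-6-ethyl-4-hydroxy-5-methyl-2H-pyran-2-one | CCc1oc(=O)c(CN(C)C)c(O)c1C
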